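**Retrosynthetic overview**
- Last step: acid removes three MOM groups and the catechol acetonide. Before that, ring C is closed at O1–C2 by an ortho-phenoxide displacing a primary chloride.
- C4–C4a: lithiated 1,3,5-tris(methoxymethoxy)benzene (ring A) adds to an α-quaternary aldehyde, and the carbinol is then oxidised.
- C3, the only stereocentre: the ring B arylmagnesium adds under chelation control to the chloromethyl ketone of (S)-isopropylideneglycerate. Glycol cleavage then erases the glycerate stereocentre, and its carbon stays as C4.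
- Key step: the aromatic Claisen [3,3] shift of the prenyl ether of pyrogallol acetonide makes the aryl–C(CH3)2(vinyl) bond. O-methylation and ortho-lithiation follow.
- Ring order: rings A and B are bought as arenes. Ring C is the only ring formed (step 10).

Assumption: 1, 2, 6 and 15 are taken as commercial, and the facial sense of step 4 is taken from the Cram chelate model (expected dr about 6:1 to 10:1, epimers separable).

Abbreviation used in names: ArB = 7-methoxy-2,2-dimethyl-6-(2-methylbut-3-en-2-yl)-1,3-benzodioxol-4-yl (ring B with its catechol held as the acetonide).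

**Step 1**
Reactants: 1 2,2-dimethyl-1,3-benzodioxol-4-ol (pyrogallol acetonide); 2 1-bromo-3-methylbut-2-ene (prenyl bromide)
Product: 3 2,2-dimethyl-4-[(3-methylbut-2-en-1-yl)oxy]-1,3-benzodioxole
Conditions: K2CO3, acetone, 56 °C
Reagents that add atoms: none
Why: Williamson ether synthesis, in which the only free phenol of the ketal (the future 4'-oxygen) displaces the primary allylic bromide by SN2 under weak base.

**Step 2 (key step)**
Reactants: 3 2,2-dimethyl-4-[(3-methylbut-2-en-1-yl)oxy]-1,3-benzodioxole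
Product: 5 4-methoxy-2,2-dimethyl-5-(2-methylbut-3-en-2-yl)-1,3-benzodioxole, via Claisen phenol 4 (not isolated)
Conditions: NMP, 200 °C, 2 h; cool to 25 °C; K2CO3, MeI
Reagents that add atoms: iodomethane, CI
Why: Aromatic Claisen rearrangement, in which the [3,3]-sigmatropic shift moves the prenyl group with allylic inversion to the only free ortho carbon (the other is the ring-fusion carbon) and makes the aryl–quaternary carbon bond, and immediate Williamson methylation of phenol 4 stops it from cyclising onto the vinyl group.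

**Step 3**
Reactants: 6 methyl (4S)-2,2-dimethyl-1,3-dioxolane-4-carboxylate
Product: 8 2-chloro-1-[(4S)-2,2-dimethyl-1,3-dioxolan-4-yl]ethan-1-one, via lithium hemiketal alkoxide 7 (not isolated)
Conditions: ICH2Cl, MeLi·LiBr, THF–Et2O, −78 °C; AcOH, −78 °C
Reagents that add atoms: chloroiodomethane, ClCI
Why: Nucleophilic acyl substitution by a lithium carbenoid made in situ by iodine–lithium exchange, in which alkoxide 7 does not collapse at −78 °C so only one CH2Cl unit adds, and the cold acidic quench leaves the bought stereocentre untouched.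

**Step 4**
Reactants: 5 4-methoxy-2,2-dimethyl-5-(2-methylbut-3-en-2-yl)-1,3-benzodioxole; 8 2-chloro-1-[(4S)-2,2-dimethyl-1,3-dioxolan-4-yl]ethan-1-one
Product: 11 (1S)-2-chloro-1-[(4S)-2,2-dimethyl-1,3-dioxolan-4-yl]-1-ArB-ethan-1-ol, via aryllithium 9 (not isolated), via arylmagnesium bromide 10 (not isolated)
Conditions: 5, n-BuLi, THF, 0 °C; MgBr2·OEt2, 0 °C; 8, −78 °C; aq NH4Cl; chromatography
Reagents that add atoms: none
Why: Directed ortho-metalation at the only CH next to a ring oxygen is followed by a chelation-controlled Grignard addition (Cram chelate model), in which magnesium ties the carbonyl oxygen to the α-oxygen of the dioxolane and the aryl group enters from the face bearing H, which sets the tertiary carbinol as S (the future 3R centre) under control of the glycerate centre, and the minor epimer is removed by chromatography.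

**Step 5**
Reactants: 11 (1S)-2-chloro-1-[(4S)-2,2-dimethyl-1,3-dioxolan-4-yl]-1-ArB-ethan-1-ol
Product: 12 (4S)-4-[(1S)-2-chloro-1-ArB-1-(methoxymethoxy)ethyl]-2,2-dimethyl-1,3-dioxolane
Conditions: MOMCl, iPr2NEt, Bu4NI (cat.), ClCH2CH2Cl, 50 °C
Reagents that add atoms: chloromethyl methyl ether, COCCl
Why: MOM ether formation (O-alkylation by the oxocarbenium-like chloride) caps the tertiary alcohol, which would otherwise be part of a second vicinal diol in step 6, and the hindered amine is too weak a base to close the chlorohydrin to an epoxide.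

**Step 6**
Reactants: 12 (4S)-4-[(1S)-2-chloro-1-ArB-1-(methoxymethoxy)ethyl]-2,2-dimethyl-1,3-dioxolane
Product: 14 (2S)-3-chloro-2-ArB-2-(methoxymethoxy)propanal, via diol 13 (not isolated)
Conditions: H5IO6, EtOAc, 25 °C
Reagents that add atoms: none
Why: Periodic acid hydrolyses the terminal aliphatic acetonide and cleaves diol 13 (Malaprade glycol cleavage), which erases the relay stereocentre and leaves its carbon as a non-enolisable aldehyde (future C4), while the less basic catechol ketal, the MOM ether and the alkene are untouched.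

**Step 7**
Reactants: 15 benzene-1,3,5-triol (phloroglucinol)
Product: 16 1,3,5-tris(methoxymethoxy)benzene
Conditions: NaH, MOMCl, DMF, 0 to 25 °C
Reagents that add atoms: chloromethyl methyl ether, COCCl
Why: Threefold Williamson-type O-alkylation of the phenoxides gives a symmetric ether whose MOM-oxy groups later direct lithiation.

**Step 8**
Reactants: 16 1,3,5-tris(methoxymethoxy)benzene; 14 (2S)-3-chloro-2-ArB-2-(methoxymethoxy)propanal
Product: 18 (2S)-3-chloro-2-ArB-2-(methoxymethoxy)-1-[2,4,6-tris(methoxymethoxy)phenyl]propan-1-ol (both C1 epimers), via aryllithium 17 (not isolated)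
Conditions: 16, n-BuLi, THF, 0 °C; 14, −78 °C; aq NH4Cl
Reagents that add atoms: none
Why: Directed ortho-metalation of the symmetric ether gives a single aryllithium whose 1,2-addition to the non-enolisable aldehyde forms the C4–C4a bond, and the new carbinol centre forms as a mixture that is removed by oxidation in step 9.

**Step 9**
Reactants: 18 (2S)-3-chloro-2-ArB-2-(methoxymethoxy)-1-[2,4,6-tris(methoxymethoxy)phenyl]propan-1-ol
Product: 19 (2S)-3-chloro-2-ArB-2-(methoxymethoxy)-1-[2,4,6-tris(methoxymethoxy)phenyl]propan-1-one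
Conditions: Dess–Martin periodinane, NaHCO3, CH2Cl2, 0 to 25 °C
Reagents that add atoms: none
Why: Dess–Martin oxidation converts the crowded benzylic alcohol into the aryl ketone under buffered conditions that leave the MOM ethers, the ketal, the alkene and the quaternary centre untouched.

**Step 10**
Reactants: 19 (2S)-3-chloro-2-ArB-2-(methoxymethoxy)-1-[2,4,6-tris(methoxymethoxy)phenyl]propan-1-one
Product: 21 (3R)-3-ArB-3,5,7-tris(methoxymethoxy)-2,3-dihydro-4H-chromen-4-one, via ortho-phenol 20 (not isolated)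
Conditions: HCl (0.2 M), MeOH–CH2Cl2, 0 °C; evaporate; K2CO3, NaI (cat.), DMF, 60 °C
Reagents that add atoms: none
Why: Acid-catalysed transacetalisation first removes a MOM group ortho to the ketone (relief of crowding and a hydrogen bond from the freed phenol to C=O), and the phenoxide then closes ring C by intramolecular Williamson etherification (6-exo-tet SN2 at CH2Cl) without breaking any bond to C3, so the configuration is kept and only the descriptor changes from S to R.

**Step 11**
Reactants: 21 (3R)-3-ArB-3,5,7-tris(methoxymethoxy)-2,3-dihydro-4H-chromen-4-one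
Product: 22 (3R)-3-[2,3-dihydroxy-4-methoxy-5-(2-methylbut-3-en-2-yl)phenyl]-3,5,7-trihydroxy-2,3-dihydro-4H-chromen-4-one (target)
Conditions: 3 M aq HCl–MeOH (1:4), 60 °C, argon
Reagents that add atoms: none
Why: Acid-catalysed acetal and ketal solvolysis frees all five hydroxyl groups, while ionisation at C3 is held back by the adjacent carbonyl group and the monosubstituted alkene flanked by OMe is not protonated, so racemisation, dehydration to the isoflavone and ring closure onto the alkene are avoided.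

**Compound list** (ArB as defined above)
1 | 2,2-dimethyl-1,3-benzodioxol-4-ol | CC1(C)Oc2cccc(O)c2O1 | starting material
2 | 1-bromo-3-methylbut-2-ene | CC(C)=CCBr | starting material
3 | 2,2-dimethyl-4-[(3-methylbut-2-en-1-yl)oxy]-1,3-benzodioxole | CC(C)=CCOc1cccc2OC(C)(C)Oc12 | intermediate
4 | 2,2-dimethyl-5-(2-methylbut-3-en-2-yl)-1,3-benzodioxol-4-ol | C=CC(C)(C)c1ccc2OC(C)(C)Oc2c1O | intermediate
5 | 4-methoxy-2,2-dimethyl-5-(2-methylbut-3-en-2-yl)-1,3-benzodioxole | C=CC(C)(C)c1ccc2OC(C)(C)Oc2c1OC | intermediate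
6 | methyl (4S)-2,2-dimethyl-1,3-dioxolane-4-carboxylate | COC(=O)[C@@H]1COC(C)(C)O1 | starting material
7 | lithium 2-chloro-1-[(4S)-2,2-dimethyl-1,3-dioxolan-4-yl]-1-methoxyethan-1-olate | [Li]OC(CCl)(OC)[C@@H]1COC(C)(C)O1 | intermediate
8 | 2-chloro-1-[(4S)-2,2-dimethyl-1,3-dioxolan-4-yl]ethan-1-one | ClCC(=O)[C@@H]1COC(C)(C)O1 | intermediate
9 | ArB-lithium | C=CC(C)(C)c1cc([Li])c2OC(C)(C)Oc2c1OC | intermediate
10 | ArB-magnesium bromide | C=CC(C)(C)c1cc([Mg]Br)c2OC(C)(C)Oc2c1OC | intermediate
11 | (1S)-2-chloro-1-[(4S)-2,2-dimethyl-1,3-dioxolan-4-yl]-1-ArB-ethan-1-ol | C=CC(C)(C)c1cc([C@@](O)(CCl)[C@@H]3COC(C)(C)O3)c2OC(C)(C)Oc2c1OC | intermediate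
12 | (4S)-4-[(1S)-2-chloro-1-ArB-1-(methoxymethoxy)ethyl]-2,2-dimethyl-1,3-dioxolane | C=CC(C)(C)c1cc([C@@](OCOC)(CCl)[C@@H]3COC(C)(C)O3)c2OC(C)(C)Oc2c1OC | intermediate
13 | (2S,3S)-4-chloro-3-ArB-3-(methoxymethoxy)butane-1,2-diol | C=CC(C)(C)c1cc([C@@](OCOC)(CCl)[C@@H](O)CO)c2OC(C)(C)Oc2c1OC | intermediate
14 | (2S)-3-chloro-2-ArB-2-(methoxymethoxy)propanal | C=CC(C)(C)c1cc([C@@](OCOC)(CCl)C=O)c2OC(C)(C)Oc2c1OC | intermediate
15 | benzene-1,3,5-triol | Oc1cc(O)cc(O)c1 | starting material
16 | 1,3,5-tris(methoxymethoxy)benzene | COCOc1cc(OCOC)cc(OCOC)c1 | intermediate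
17 | [2,4,6-tris(methoxymethoxy)phenyl]lithium | [Li]c1c(OCOC)cc(OCOC)cc1OCOC | intermediate
18 | (2S)-3-chloro-2-ArB-2-(methoxymethoxy)-1-[2,4,6-tris(methoxymethoxy)phenyl]propan-1-ol, C1 epimers | C=CC(C)(C)c1cc([C@@](OCOC)(CCl)C(O)c3c(OCOC)cc(OCOC)cc3OCOC)c2OC(C)(C)Oc2c1OC | intermediate
19 | (2S)-3-chloro-2-ArB-2-(methoxymethoxy)-1-[2,4,6-tris(methoxymethoxy)phenyl]propan-1-one | C=CC(C)(C)c1cc([C@@](OCOC)(CCl)C(=O)c3c(OCOC)cc(OCOC)cc3OCOC)c2OC(C)(C)Oc2c1OC | intermediate
20 | (2S)-3-chloro-1-[2-hydroxy-4,6-bis(methoxymethoxy)phenyl]-2-ArB-2-(methoxymethoxy)propan-1-one | C=CC(C)(C)c1cc([C@@](OCOC)(CCl)C(=O)c3c(O)cc(OCOC)cc3OCOC)c2OC(C)(C)Oc2c1OC | intermediate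
21 | (3R)-3-ArB-3,5,7-tris(methoxymethoxy)-2,3-dihydro-4H-chromen-4-one | C=CC(C)(C)c1cc([C@@]3(OCOC)COc4cc(OCOC)cc(OCOC)c4C3=O)c2OC(C)(C)Oc2c1OC | intermediate
22 | (3R)-3-[2,3-dihydroxy-4-methoxy-5-(2-methylbut-3-en-2-yl)phenyl]-3,5,7-trihydroxy-2,3-dihydro-4H-chromen-4-one | C=CC(C)(C)c1cc([C@@]2(O)COc3cc(O)cc(O)c3C2=O)c(O)c(O)c1OC | target

**Total step count:** 11.
**Longest linear sequence:** 9 steps (1, 2, 4, 5, 6, 8, 9, 10, 11).

**Three steps most likely to fail**

Step 2. The crowded dienone may pass the allyl group on to the free para carbon, giving the normal prenyl isomer, or phenol 4 may cyclise before it is capped.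
- The fallback sets out from 1 and comes back at aryllithium 9. It puts a bromine on the para carbon, where it serves both as blocker and as lithiation handle.
- NBS in MeCN at −20 °C gives 7-bromo-2,2-dimethyl-1,3-benzodioxol-4-ol F1.
- Prenyl bromide 2 and K2CO3 give 7-bromo-2,2-dimethyl-4-[(3-methylbut-2-en-1-yl)oxy]-1,3-benzodioxole F2.
- Heating in NMP can now lead only to 7-bromo-2,2-dimethyl-5-(2-methylbut-3-en-2-yl)-1,3-benzodioxol-4-ol F3.
- MeI and K2CO3 give 7-bromo-4-methoxy-2,2-dimethyl-5-(2-methylbut-3-en-2-yl)-1,3-benzodioxole F4.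
- Bromine–lithium exchange with n-BuLi at −78 °C delivers 9 without any directed metalation.

Step 4. The Grignard reagent may enolise the chloroketone, or the chelate may give a poor diastereomer ratio.
- The fallback sets out from 9 and comes back at aldehyde 14. It reverses the order in which the two groups are brought to the carbinol carbon.
- Methyl (4R)-2,2-dimethyl-1,3-dioxolane-4-carboxylate F5 is converted with MeNH(OMe)·HCl and iPrMgCl into (4R)-N-methoxy-N,2,2-trimethyl-1,3-dioxolane-4-carboxamide F6.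
- 9 acylates F6 to give the aryl ketone ArB [(4R)-2,2-dimethyl-1,3-dioxolan-4-yl] ketone F7.
- ClCH2MgCl·LiCl, made from ICH2Cl and iPrMgCl·LiCl at −78 °C in the presence of F7, adds under the same chelate model. With the groups exchanged and the relay centre inverted, this gives (1S)-2-chloro-1-[(4R)-2,2-dimethyl-1,3-dioxolan-4-yl]-1-ArB-ethan-1-ol F8.
- MOMCl and iPr2NEt give the MOM ether (4R)-4-[(1S)-2-chloro-1-ArB-1-(methoxymethoxy)ethyl]-2,2-dimethyl-1,3-dioxolane F9.
- H5IO6 removes the relay centre and gives 14.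

Step 10. The single ortho MOM group may not come off cleanly, and the SN2 closure at a CH2Cl next to a fully substituted carbon may be too slow.
- The fallback sets out from 19 and comes back at 22. It closes ring C through an epoxide instead of by direct displacement.
- 1 M HCl in MeOH at 40 °C removes all four MOM groups and gives (2S)-3-chloro-2-ArB-2-hydroxy-1-(2,4,6-trihydroxyphenyl)propan-1-one F10.
- K2CO3 in acetone at 25 °C closes the tertiary alkoxide onto CH2Cl to give [(2R)-2-ArB-oxiran-2-yl](2,4,6-trihydroxyphenyl)methanone F11.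
- In the same flask the ortho-phenoxide opens F11 at its CH2 end, with the C3–O bond untouched, to give (3R)-3-ArB-3,5,7-trihydroxy-2,3-dihydro-4H-chromen-4-one F12.
- The conditions of step 11 then remove the catechol ketal and give 22.

**Further compounds**
F1 | step 2 | 7-bromo-2,2-dimethyl-1,3-benzodioxol-4-ol | CC1(C)Oc2c(Br)ccc(O)c2O1
F2 | step 2 | 7-bromo-2,2-dimethyl-4-[(3-methylbut-2-en-1-yl)oxy]-1,3-benzodioxole | CC(C)=CCOc1ccc(Br)c2OC(C)(C)Oc12
F3 | step 2 | 7-bromo-2,2-dimethyl-5-(2-methylbut-3-en-2-yl)-1,3-benzodioxol-4-ol | C=CC(C)(C)c1cc(Br)c2OC(C)(C)Oc2c1O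
F4 | step 2 | 7-bromo-4-methoxy-2,2-dimethyl-5-(2-methylbut-3-en-2-yl)-1,3-benzodioxole | C=CC(C)(C)c1cc(Br)c2OC(C)(C)Oc2c1OC
F5 | step 4 | methyl (4R)-2,2-dimethyl-1,3-dioxolane-4-carboxylate | COC(=O)[C@H]1COC(C)(C)O1
F6 | step 4 | (4R)-N-methoxy-N,2,2-trimethyl-1,3-dioxolane-4-carboxamide | CON(C)C(=O)[C@H]1COC(C)(C)O1
F7 | step 4 | ArB [(4R)-2,2-dimethyl-1,3-dioxolan-4-yl] ketone | C=CC(C)(C)c1cc(C(=O)[C@H]3COC(C)(C)O3)c2OC(C)(C)Oc2c1OC
F8 | step 4 | (1S)-2-chloro-1-[(4R)-2,2-dimethyl-1,3-dioxolan-4-yl]-1-ArB-ethan-1-ol | C=CC(C)(C)c1cc([C@@](O)(CCl)[C@H]3COC(C)(C)O3)c2OC(C)(C)Oc2c1OC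
F9 | step 4 | (4R)-4-[(1S)-2-chloro-1-ArB-1-(methoxymethoxy)ethyl]-2,2-dimethyl-1,3-dioxolane | C=CC(C)(C)c1cc([C@@](OCOC)(CCl)[C@H]3COC(C)(C)O3)c2OC(C)(C)Oc2c1OC
F10 | step 10 | (2S)-3-chloro-2-ArB-2-hydroxy-1-(2,4,6-trihydroxyphenyl)propan-1-one | C=CC(C)(C)c1cc([C@@](O)(CCl)C(=O)c3c(O)cc(O)cc3O)c2OC(C)(C)Oc2c1OC
F11 | step 10 | [(2R)-2-ArB-oxiran-2-yl](2,4,6-trihydroxyphenyl)methanone | C=CC(C)(C)c1cc([C@@]3(CO3)C(=O)c4c(O)cc(O)cc4O)c2OC(C)(C)Oc2c1OC
F12 | step 10 | (3R)-3-ArB-3,5,7-trihydroxy-2,3-dihydro-4H-chromen-4-one | C=CC(C)(C)c1cc([C@@]3(O)COc4cc(O)cc(O)c4C3=O)c2OC(C)(C)Oc2c1OC
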